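How far does the starting complex get in 10 d, and where does the incoming ligand end up?

- part of the starting complex that has reacted at 10 d
- share of free incoming ligand in free incoming ligand and idle adduct A together, at 10 d

| setting | Tuesday's | Sunday's | Saturday's | flask |
|---|---|---|---|---|
| starting complex | 13 mM | 13 mM | 13 mM | 13 mM |
| incoming ligand | 4.5 mM | 18 mM | 9.1 mM | 9.10 mM |
| leaving ligand | 6.5 mM | 6.5 mM | 6.5 mM | 6.50 mM |
| scavenger | 13 mM | 13 mM | 20 mM | 13.0 mM |
| remark | run made earlier | run made earlier | run made earlier |  |
| time |  |  |  | 10 d |

| run | time / d | starting complex / % | complex with two exchanged / % |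
|---|---|---|---|
| Tuesday's | 1.25 | 70.5 | 5.4 |
| Tuesday's | 2.50 | 70.2 | 4.3 |
| Tuesday's | 3.00 | 70.5 | 5.4 |
| Tuesday's | 5.00 | 70.8 | 5.2 |
| Tuesday's | 6.00 | 70.6 | 4.7 |
| Tuesday's | 8.00 | 70.6 | 5.1 |
| Sunday's | 0.417 | 39.2 | 25.5 |
| Sunday's | 1.25 | 27.8 | 36.9 |
| Sunday's | 2.50 | 23.0 | 38.3 |
| Sunday's | 3.00 | 21.0 | 36.8 |
| Sunday's | 5.00 | 18.0 | 34.0 |
| Sunday's | 6.00 | 16.4 | 32.0 |
| Sunday's | 8.00 | 14.3 | 29.7 |
| Saturday's | 1.67 | 48.2 | 17.9 |
| Saturday's | 3.00 | 47.8 | 18.5 |
| Saturday's | 5.00 | 48.1 | 19.0 |
| Saturday's | 6.00 | 48.2 | 17.7 |
| Saturday's | 8.00 | 48.1 | 18.5 |

(readings scatter by 0.5 percentage points)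

- what is said of complex with two exchanged includes idle adduct B
- what is said of leaving ligand includes idle adduct A
- the numbers in the tables scatter with a standard deviation of 0.5 percentage points
- steps thought possible: starting complex + incoming ligand <-> leaving ligand + complex with one exchanged; complex with one exchanged + incoming ligand <-> leaving ligand + complex with two exchanged; leaving ligand + incoming ligand <-> idle adduct A; scavenger + leaving ligand -> scavenged by-product; complex with two exchanged + incoming ligand <-> idle adduct B; complex with one exchanged -> side product
- the earlier runs do not show how much of incoming ligand is bound; that part of a forecast is a guess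

Each incoming ligand taken up frees one leaving ligand, and the scavenger removes leaving ligand. Reckon 2.60 mM for this flask as leaving ligand charged plus incoming ligand charged minus scavenger charged, the surplus. Tuesday's run (−2.00 mM) and Saturday's (−4.40 mM) have a negative surplus, and their [starting complex] lies flat from the first reading. Sunday's (11.5 mM) has a positive one and keeps sinking.

Now the curve of this flask. Sunday's first reading, scaled to this charge of incoming ligand, gives a mean slope of ln[starting complex] near 1.14 d⁻¹ over the first stretch. The knee should come when uptake reaches 6.50 mM, where charged and released leaving ligand together equal the 13.0 mM of scavenger. Between Tuesday's and Saturday's levels, that uptake means about 39.2% reacted, near 0.438 d. Watch for that bend.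

Beyond it, the last 2.60 mM of incoming ligand has to go in against free leaving ligand. Saturday's run, with the same charge of incoming ligand, reads 51.9% reacted, so the curve should bend toward that level. Sunday's [starting complex] still loses 0.167 of a decade from 3.00 d to 8.00 d, so this reckoning puts c somewhat above that level. The share fr stays a guess.

The forecast said 58% and 45%, holding that “about 2.5 mM excess makes exchange reversible”. The flask gives 56.5% and 33.6%.

    starting complex + incoming ligand ⇌ leaving ligand + complex with one exchanged (K = 54.0, k = 14.0 M⁻¹ h⁻¹)
    complex with one exchanged + incoming ligand ⇌ leaving ligand + complex with two exchanged (K = 12.0, k = 16.0 M⁻¹ h⁻¹)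
    leaving ligand + incoming ligand ⇌ idle adduct A, settled at all times (K = 850 M⁻¹)
    scavenger + leaving ligand → scavenged by-product (k = 560 M⁻¹ h⁻¹)
    complex with two exchanged + incoming ligand ⇌ idle adduct B, settled at all times (K = 31.0 M⁻¹)
    complex with one exchanged → side product (k = 0.00500 h⁻¹)

In the flask, the half-life of free leaving ligand against scavenger, 0.19 h, is far shorter than the 0.39 d of starting complex by the forward rate of its step alone, both at 0.0879 d. By 1.00 d scavenger stands at 0.00593% of its charge, and at 10.0 d free leaving ligand and idle adduct A together hold 2.43 mM against the surplus of 2.60 mM. The neighbour charged with 3.6 mM of incoming ligand has a surplus of −2.90 mM, and at 10.0 d it holds 2.90 mM of unused scavenger.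

The earlier runs and the new flask come from a simulation with made-up constants; scatter was added.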